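**Retrosynthetic overview**

1. Numbering used below (halimane type): ring A = C1H=, C2(=O), C3H2, C4Me2, C5H, C10; ring B = C5–C10 with C8HMe and quaternary C9; chain C11–C16 on C9, with C13 bearing the CH2O group and C16 bearing the furan.
2. Endgame: hydrogen sulfate ⇐ primary alcohol (O-sulfation) ⇐ silyl ether; furan ⇐ C16 bromide + 3-bromofuran (Negishi). Both acid-sensitive groups arrive after the cationic chemistry.
3. Ring A ⇐ ring B acid chloride + isobutylene, cutting C2–C3 and C4–C5. The C3H2–C4Me2 unit of ring A is an isobutylene unit lying between the acyl carbon C2 and the ring-fusion carbon C5, and the C1=C10 enone bond is where the last cation loses its proton. One acylative [4+2] annulation therefore builds ring A, the quaternary C4 and the C5 stereocentre.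
4. Ring B (bought as 2-iodocyclohex-2-en-1-one) is dressed first: C8 by catalytic asymmetric conjugate methylation, C9 by methylation of the resulting enolate, the C1–C2 arm on C10 by enol triflate/Reformatsky–Negishi coupling.
5. C9–C11 ⇐ B-alkyl Suzuki coupling with a terminal alkene whose C13 stereocentre comes from a copper-catalysed SN2′ allylic alkylation. Ring order: ring B (purchased), then ring A (key step), furan ring attached last.

Key step: step 10

Remark: the target is drawn as the hydrogen sulfate; step 13 frees it from its pyridinium salt on an acidic resin in the cold, and it should be stored as a salt because the furan is acid-sensitive.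
Remark: for the chiral ligands of steps 3 and 5 the enantiomer that gives the stated configuration is meant; the sense of induction is to be confirmed on the first run.

**Route**

Step 1
Reactants: 1 (E)-but-2-ene-1,4-diol
Product: 2 (E)-4-{[tert-butyl(diphenyl)silyl]oxy}but-2-en-1-ol
Conditions: NaH (1.0 equiv), THF, 0 °C → rt; then t-BuPh2SiCl (1.0 equiv), rt
Reagents that add atoms: tert-butylchlorodiphenylsilane, CC(C)(C)[Si](Cl)(c1ccccc1)c1ccccc1
Why: Monosilylation of a symmetrical diol through its sparingly soluble monosodium alkoxide (O-silylation), which should react once only.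

Step 2
Reactants: 2 (E)-4-{[tert-butyl(diphenyl)silyl]oxy}but-2-en-1-ol
Product: 3 {[(E)-4-bromobut-2-en-1-yl]oxy}(tert-butyl)diphenylsilane
Conditions: CBr4, PPh3, CH2Cl2, 0 °C
Reagents that add atoms: tetrabromomethane, BrC(Br)(Br)Br
Why: Appel bromination of a primary allylic alcohol, an SN2 process that should keep the E geometry.

Step 3
Reactants: 3 {[(E)-4-bromobut-2-en-1-yl]oxy}(tert-butyl)diphenylsilane; 4 (3-bromopropoxy)(tert-butyl)dimethylsilane
Product: 6 tert-butyl{[(2S)-5-{[tert-butyl(dimethyl)silyl]oxy}-2-ethenylpentyl]oxy}diphenylsilane, via Grignard reagent 5 (not isolated)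
Conditions: 4, Mg, Et2O, rt (gives 5); then slow addition to 3, CuBr·SMe2 (3 mol %), Taniaphos (3.5 mol %), CH2Cl2, −78 °C
Reagents that add atoms: none
Why: Copper-catalysed asymmetric allylic alkylation (SN2′) of an E-allylic bromide with a Grignard reagent, in which the chiral ferrocenyl diphosphine–copper complex delivers the alkyl group to one enantiotopic face of the γ-carbon and so sets C13 (S) next to a new terminal vinyl group.

Step 4
Reactants: 6 tert-butyl{[(2S)-5-{[tert-butyl(dimethyl)silyl]oxy}-2-ethenylpentyl]oxy}diphenylsilane; 7 2-iodocyclohex-2-en-1-one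
Product: 9 2-[(3R)-6-{[tert-butyl(dimethyl)silyl]oxy}-3-({[tert-butyl(diphenyl)silyl]oxy}methyl)hexyl]cyclohex-2-en-1-one, via alkylborane 8 (not isolated)
Conditions: 9-BBN (1.2 equiv), THF, 0 °C → rt (gives 8); then 7, PdCl2(dppf) (5 mol %), AsPh3 (10 mol %), Cs2CO3, DMF/H2O, rt
Reagents that add atoms: none
Why: Anti-Markovnikov hydroboration of the vinyl group followed by B-alkyl Suzuki–Miyaura coupling with the α-iodoenone forms the C9–C11 bond without touching C13 (the descriptor changes to R only because of the priority rules).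

Step 5
Reactants: 9 2-[(3R)-6-{[tert-butyl(dimethyl)silyl]oxy}-3-({[tert-butyl(diphenyl)silyl]oxy}methyl)hexyl]cyclohex-2-en-1-one
Product: 11 (2R,3R)-2-[(3R)-6-{[tert-butyl(dimethyl)silyl]oxy}-3-({[tert-butyl(diphenyl)silyl]oxy}methyl)hexyl]-2,3-dimethylcyclohexan-1-one, via magnesium enolate 10 (not isolated)
Conditions: MeMgBr (1.5 equiv), Cu(OTf)2 (4 mol %), chiral imidazolinium salt (NHC precursor, 5 mol %), Et2O, −30 °C (gives 10); then MeI (5 equiv), DMPU, −30 °C → rt
Reagents that add atoms: methylmagnesium bromide, C[Mg]Br; iodomethane, CI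
Why: Copper-catalysed asymmetric conjugate addition of a methyl Grignard reagent to the 2-alkyl enone sets C8 (R) under catalyst control, and the regiodefined magnesium enolate is then C-methylated anti to the new C8 methyl (pseudoaxial to avoid A(1,2) strain with the C9 chain), which gives the quaternary C9 (R) with the two methyl groups trans.

Step 6
Reactants: 11 (2R,3R)-2-[(3R)-6-{[tert-butyl(dimethyl)silyl]oxy}-3-({[tert-butyl(diphenyl)silyl]oxy}methyl)hexyl]-2,3-dimethylcyclohexan-1-one
Product: 12 (2R,3R)-2-[(3R)-6-bromo-3-({[tert-butyl(diphenyl)silyl]oxy}methyl)hexyl]-2,3-dimethylcyclohexan-1-one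
Conditions: Ph3PBr2 (1.2 equiv), CH2Cl2, 0 °C → rt
Reagents that add atoms: dibromotriphenylphosphorane, BrP(Br)(c1ccccc1)(c1ccccc1)c1ccccc1
Why: Direct conversion of a silyl ether into a bromide (activation of the ether oxygen by the phosphonium, loss of the silyl bromide, SN2 by bromide), which should take the unhindered tert-butyldimethylsilyl ether and leave the much bulkier tert-butyldiphenylsilyl ether and the ketone alone.

Step 7
Reactants: 12 (2R,3R)-2-[(3R)-6-bromo-3-({[tert-butyl(diphenyl)silyl]oxy}methyl)hexyl]-2,3-dimethylcyclohexan-1-one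
Product: 13 (5R,6R)-6-[(3R)-6-bromo-3-({[tert-butyl(diphenyl)silyl]oxy}methyl)hexyl]-5,6-dimethylcyclohex-1-en-1-yl trifluoromethanesulfonate
Conditions: KN(SiMe3)2, THF, −78 °C; then PhNTf2, −78 → 0 °C
Reagents that add atoms: N-phenylbis(trifluoromethanesulfonimide), O=S(=O)(N(c1ccccc1)S(=O)(=O)C(F)(F)F)C(F)(F)F
Why: Enolisation can only go toward C5 because C9 is quaternary, and O-triflation of the potassium enolate (enol triflate formation) fixes the C5=C10 double bond.

Step 8
Reactants: 13 (5R,6R)-6-[(3R)-6-bromo-3-({[tert-butyl(diphenyl)silyl]oxy}methyl)hexyl]-5,6-dimethylcyclohex-1-en-1-yl trifluoromethanesulfonate; 14 bromo(2-tert-butoxy-2-oxoethyl)zinc (Reformatsky reagent of tert-butyl bromoacetate)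
Product: 15 tert-butyl 2-{(5R,6R)-6-[(3R)-6-bromo-3-({[tert-butyl(diphenyl)silyl]oxy}methyl)hexyl]-5,6-dimethylcyclohex-1-en-1-yl}acetate
Conditions: Pd2(dba)3 (2.5 mol %), XPhos (10 mol %), THF, 60 °C
Reagents that add atoms: none
Why: Negishi-type cross-coupling of a zinc ester enolate with an alkenyl triflate puts the C1–C2 arm on C10 and keeps the alkene in the ring (β,γ to the ester), the primary alkyl bromide being much slower in oxidative addition.

Step 9
Reactants: 15 tert-butyl 2-{(5R,6R)-6-[(3R)-6-bromo-3-({[tert-butyl(diphenyl)silyl]oxy}methyl)hexyl]-5,6-dimethylcyclohex-1-en-1-yl}acetate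
Product: 16 2-{(5R,6R)-6-[(3R)-6-bromo-3-({[tert-butyl(diphenyl)silyl]oxy}methyl)hexyl]-5,6-dimethylcyclohex-1-en-1-yl}acetic acid
Conditions: aq. H3PO4 (85 %), toluene, rt
Reagents that add atoms: none
Why: Acidolysis of the tert-butyl ester (E1 loss of 2-methylpropene) with a weak acid that should neither protonate the trisubstituted alkene nor cleave the tert-butyldiphenylsilyl ether.

Step 10
Reactants: 16 2-{(5R,6R)-6-[(3R)-6-bromo-3-({[tert-butyl(diphenyl)silyl]oxy}methyl)hexyl]-5,6-dimethylcyclohex-1-en-1-yl}acetic acid; 17 2-methylpropene (isobutylene)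
Product: 19 (4aS,7R,8R)-8-[(3R)-6-bromo-3-({[tert-butyl(diphenyl)silyl]oxy}methyl)hexyl]-4,4,7,8-tetramethyl-4,4a,5,6,7,8-hexahydronaphthalen-2(3H)-one, via acid chloride 18 (not isolated)
Conditions: (COCl)2 (1.5 equiv), DMF (cat.), CH2Cl2, 0 °C → rt, evaporation (gives 18); then 17 (10 equiv), SnCl4 (1.2 equiv), CH2Cl2 (0.01 M), −78 → −40 °C; then Et3N, −40 °C → rt
Reagents that add atoms: none
Why: Proposed new method: SnCl4 activates acid chloride 18 to an acylium equivalent at C2 that is attacked by the CH2 terminus of isobutylene (C2–C3 bond, Markovnikov), the resulting tertiary C4 cation sits in a 1,6-relationship to C5 and is captured by the C5=C10 alkene (C4–C5 bond), and the tertiary C10 cation loses the C1 proton, now alpha to the complexed ketone, to give the conjugated C1=C10 enone (a C10 chloride, if formed, loses HCl on the Et3N quench). The closest known reaction types are the Friedel–Crafts (Darzens–Nenitzescu) acylation of alkenes, which gives the same beta-keto cation from acyl chlorides and isobutylene, and the AlCl3-mediated acylation–cycloalkylation of arylacetyl chlorides with alkenes to 2-tetralones, in which an arene instead of the C5=C10 alkene ends the sequence; new is the use of a ring alkene as internal terminator. Ring A is closed by a 6-endo-trig cation–olefin closure within a formal [4+2] annulation, and the alternative 5-exo closure at C10 is excluded because it would give a secondary cation and a spiro ring. The only new stereocentre, C5, is controlled by the C8/C9 pair: in the half-chair of ring B that keeps the C8 methyl equatorial the C9 chain is pseudoaxial (also favoured by A(1,2) strain with the C10 arm) and shields its face, so C4 is delivered to the face of the C9 methyl and H-5 ends cis to the chain (5S), whereas the other half-chair has an axial methyl on each face. The step needs acylation of isobutylene in preference to the ring alkene of a second molecule and to the silyl ether oxygen, which the tenfold excess of the unhindered 1,1-disubstituted alkene, high dilution and low temperature should secure, and it needs ring closure to win over proton loss or chloride capture at C4, both of which are reversible under SnCl4/HCl and feed the same cation again.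

Step 11
Reactants: 19 (4aS,7R,8R)-8-[(3R)-6-bromo-3-({[tert-butyl(diphenyl)silyl]oxy}methyl)hexyl]-4,4,7,8-tetramethyl-4,4a,5,6,7,8-hexahydronaphthalen-2(3H)-one; 20 3-bromofuran
Product: 22 (4aS,7R,8R)-8-[(3S)-3-({[tert-butyl(diphenyl)silyl]oxy}methyl)-6-(furan-3-yl)hexyl]-4,4,7,8-tetramethyl-4,4a,5,6,7,8-hexahydronaphthalen-2(3H)-one, via alkylzinc bromide 21 (not isolated)
Conditions: Zn dust (activated with BrCH2CH2Br and Me3SiCl), LiCl, THF, 50 °C (gives 21); then 20, Pd(OAc)2 (2 mol %), SPhos (4 mol %), THF, rt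
Reagents that add atoms: none
Why: Zinc insertion into the primary C–Br bond and Negishi sp3–sp2 cross-coupling with 3-bromofuran, an alkylzinc halide being unreactive toward the hindered enone (the C13 descriptor returns to S by the priority rules only).

Step 12
Reactants: 22 (4aS,7R,8R)-8-[(3S)-3-({[tert-butyl(diphenyl)silyl]oxy}methyl)-6-(furan-3-yl)hexyl]-4,4,7,8-tetramethyl-4,4a,5,6,7,8-hexahydronaphthalen-2(3H)-one
Product: 23 (4aS,7R,8R)-8-[(3S)-6-(furan-3-yl)-3-(hydroxymethyl)hexyl]-4,4,7,8-tetramethyl-4,4a,5,6,7,8-hexahydronaphthalen-2(3H)-one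
Conditions: Bu4NF (1.5 equiv), AcOH (1.5 equiv), THF, 0 °C → rt
Reagents that add atoms: none
Why: Fluoride-induced desilylation, buffered with acetic acid so that the enone is not enolised toward the epimerisable C5.

Step 13
Reactants: 23 (4aS,7R,8R)-8-[(3S)-6-(furan-3-yl)-3-(hydroxymethyl)hexyl]-4,4,7,8-tetramethyl-4,4a,5,6,7,8-hexahydronaphthalen-2(3H)-one
Product: 24 (2S)-5-(furan-3-yl)-2-{2-[(1R,2R,4aS)-1,2,5,5-tetramethyl-7-oxo-1,2,3,4,4a,5,6,7-octahydronaphthalen-1-yl]ethyl}pentyl hydrogen sulfate (CNP0424620.3)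
Conditions: SO3·pyridine (3 equiv), pyridine, rt; then cation-exchange resin (H+ form), MeOH, 0 °C
Reagents that add atoms: sulfur trioxide–pyridine complex, [O-]S(=O)(=O)[n+]1ccccc1
Why: O-Sulfation of the only hydroxyl group with a mild SO3 donor, followed by proton exchange of the pyridinium salt, gives the hydrogen sulfate without touching furan or enone.

**Compound list**

1 | (E)-but-2-ene-1,4-diol | OC/C=C/CO | starting material
2 | (E)-4-{[tert-butyl(diphenyl)silyl]oxy}but-2-en-1-ol | OC/C=C/CO[Si](c1ccccc1)(c1ccccc1)C(C)(C)C | intermediate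
3 | {[(E)-4-bromobut-2-en-1-yl]oxy}(tert-butyl)diphenylsilane | BrC/C=C/CO[Si](c1ccccc1)(c1ccccc1)C(C)(C)C | intermediate
4 | (3-bromopropoxy)(tert-butyl)dimethylsilane | BrCCCO[Si](C)(C)C(C)(C)C | starting material
5 | (3-{[tert-butyl(dimethyl)silyl]oxy}propyl)magnesium bromide | Br[Mg]CCCO[Si](C)(C)C(C)(C)C | intermediate (not isolated)
6 | tert-butyl{[(2S)-5-{[tert-butyl(dimethyl)silyl]oxy}-2-ethenylpentyl]oxy}diphenylsilane | C=C[C@H](CCCO[Si](C)(C)C(C)(C)C)CO[Si](c1ccccc1)(c1ccccc1)C(C)(C)C | intermediate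
7 | 2-iodocyclohex-2-en-1-one | O=C1CCCC=C1I | starting material
8 | 9-[(3R)-6-{[tert-butyl(dimethyl)silyl]oxy}-3-({[tert-butyl(diphenyl)silyl]oxy}methyl)hexyl]-9-borabicyclo[3.3.1]nonane | B1(C2CCCC1CCC2)CC[C@H](CCCO[Si](C)(C)C(C)(C)C)CO[Si](c1ccccc1)(c1ccccc1)C(C)(C)C | intermediate (not isolated)
9 | 2-[(3R)-6-{[tert-butyl(dimethyl)silyl]oxy}-3-({[tert-butyl(diphenyl)silyl]oxy}methyl)hexyl]cyclohex-2-en-1-one | O=C1CCCC=C1CC[C@H](CCCO[Si](C)(C)C(C)(C)C)CO[Si](c1ccccc1)(c1ccccc1)C(C)(C)C | intermediate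
10 | bromomagnesium (3R)-2-[(3R)-6-{[tert-butyl(dimethyl)silyl]oxy}-3-({[tert-butyl(diphenyl)silyl]oxy}methyl)hexyl]-3-methylcyclohex-1-en-1-olate | C[C@@H]1CCCC(O[Mg]Br)=C1CC[C@H](CCCO[Si](C)(C)C(C)(C)C)CO[Si](c1ccccc1)(c1ccccc1)C(C)(C)C | intermediate (not isolated)
11 | (2R,3R)-2-[(3R)-6-{[tert-butyl(dimethyl)silyl]oxy}-3-({[tert-butyl(diphenyl)silyl]oxy}methyl)hexyl]-2,3-dimethylcyclohexan-1-one | C[C@@H]1CCCC(=O)[C@]1(C)CC[C@H](CCCO[Si](C)(C)C(C)(C)C)CO[Si](c1ccccc1)(c1ccccc1)C(C)(C)C | intermediate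
12 | (2R,3R)-2-[(3R)-6-bromo-3-({[tert-butyl(diphenyl)silyl]oxy}methyl)hexyl]-2,3-dimethylcyclohexan-1-one | C[C@@H]1CCCC(=O)[C@]1(C)CC[C@H](CCCBr)CO[Si](c1ccccc1)(c1ccccc1)C(C)(C)C | intermediate
13 | (5R,6R)-6-[(3R)-6-bromo-3-({[tert-butyl(diphenyl)silyl]oxy}methyl)hexyl]-5,6-dimethylcyclohex-1-en-1-yl trifluoromethanesulfonate | C[C@@H]1CCC=C(OS(=O)(=O)C(F)(F)F)[C@]1(C)CC[C@H](CCCBr)CO[Si](c1ccccc1)(c1ccccc1)C(C)(C)C | intermediate
14 | bromo(2-tert-butoxy-2-oxoethyl)zinc | CC(C)(C)OC(=O)C[Zn]Br | starting material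
15 | tert-butyl 2-{(5R,6R)-6-[(3R)-6-bromo-3-({[tert-butyl(diphenyl)silyl]oxy}methyl)hexyl]-5,6-dimethylcyclohex-1-en-1-yl}acetate | C[C@@H]1CCC=C(CC(=O)OC(C)(C)C)[C@]1(C)CC[C@H](CCCBr)CO[Si](c1ccccc1)(c1ccccc1)C(C)(C)C | intermediate
16 | 2-{(5R,6R)-6-[(3R)-6-bromo-3-({[tert-butyl(diphenyl)silyl]oxy}methyl)hexyl]-5,6-dimethylcyclohex-1-en-1-yl}acetic acid | C[C@@H]1CCC=C(CC(=O)O)[C@]1(C)CC[C@H](CCCBr)CO[Si](c1ccccc1)(c1ccccc1)C(C)(C)C | intermediate
17 | 2-methylpropene (isobutylene) | CC(C)=C | starting material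
18 | 2-{(5R,6R)-6-[(3R)-6-bromo-3-({[tert-butyl(diphenyl)silyl]oxy}methyl)hexyl]-5,6-dimethylcyclohex-1-en-1-yl}acetyl chloride | C[C@@H]1CCC=C(CC(=O)Cl)[C@]1(C)CC[C@H](CCCBr)CO[Si](c1ccccc1)(c1ccccc1)C(C)(C)C | intermediate (not isolated)
19 | (4aS,7R,8R)-8-[(3R)-6-bromo-3-({[tert-butyl(diphenyl)silyl]oxy}methyl)hexyl]-4,4,7,8-tetramethyl-4,4a,5,6,7,8-hexahydronaphthalen-2(3H)-one | C[C@@H]1CC[C@@H]2C(=CC(=O)CC2(C)C)[C@]1(C)CC[C@H](CCCBr)CO[Si](c1ccccc1)(c1ccccc1)C(C)(C)C | intermediate
20 | 3-bromofuran | Brc1ccoc1 | starting material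
21 | alkylzinc bromide of 19 (ZnBr in place of Br at C16, otherwise unchanged) | C[C@@H]1CC[C@@H]2C(=CC(=O)CC2(C)C)[C@]1(C)CC[C@H](CCC[Zn]Br)CO[Si](c1ccccc1)(c1ccccc1)C(C)(C)C | intermediate (not isolated)
22 | (4aS,7R,8R)-8-[(3S)-3-({[tert-butyl(diphenyl)silyl]oxy}methyl)-6-(furan-3-yl)hexyl]-4,4,7,8-tetramethyl-4,4a,5,6,7,8-hexahydronaphthalen-2(3H)-one | C[C@@H]1CC[C@@H]2C(=CC(=O)CC2(C)C)[C@]1(C)CC[C@H](CCCc1ccoc1)CO[Si](c1ccccc1)(c1ccccc1)C(C)(C)C | intermediate
23 | (4aS,7R,8R)-8-[(3S)-6-(furan-3-yl)-3-(hydroxymethyl)hexyl]-4,4,7,8-tetramethyl-4,4a,5,6,7,8-hexahydronaphthalen-2(3H)-one | C[C@@H]1CC[C@@H]2C(=CC(=O)CC2(C)C)[C@]1(C)CC[C@H](CCCc1ccoc1)CO | intermediate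
24 | (2S)-5-(furan-3-yl)-2-{2-[(1R,2R,4aS)-1,2,5,5-tetramethyl-7-oxo-1,2,3,4,4a,5,6,7-octahydronaphthalen-1-yl]ethyl}pentyl hydrogen sulfate | C[C@@H]1CC[C@@H]2C(=CC(=O)CC2(C)C)[C@]1(C)CC[C@H](CCCc1ccoc1)COS(=O)(=O)O | target

**Step count and risks**

Total step count: 13. Longest linear sequence: 13 steps (1 → 24; all other building blocks are purchased).

Steps most likely to fail:

1. Step 10 (proposed new method). What may go wrong: cationic oligomerisation of isobutylene or acylation of the ring alkene of a second molecule; loss of a proton or capture of chloride at C4 before the ring closes; loss of CO from the acylium; insufficient facial selectivity at C5. The fallback is stepwise and uses known chemistry; it sets out from acid 16 and comes back at enone 19. Acid 16 is condensed with N,O-dimethylhydroxylamine hydrochloride (EDC·HCl, i-Pr2NEt, CH2Cl2) to the N-methoxy-N-methylamide F1. (2-Methylallyl)magnesium chloride (THF, −78 °C) then gives the 2-methylallyl ketone F2 by acyl substitution, so the C2–C3 bond is made by a nucleophile and no intermolecular cationic step is needed. F2 is cyclised with a Brønsted acid (CF3SO3H cat., CH2Cl2, −40 → 0 °C): protonation of the 2-methylallyl group gives the same C4 cation, which closes onto C5=C10 in a conventional proton-initiated cation–olefin cyclisation and ends as 19.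

2. Step 5. What may go wrong: slow or poorly enantioselective conjugate addition of a methyl group to the α-substituted enone, and failure of the hindered magnesium enolate to undergo C-methylation. The fallback sets out from enone 9 and comes back at ketone 11. Corey–Bakshi–Shibata reduction of 9 (the oxazaborolidine enantiomer that gives the 1S alcohol, BH3·SMe2, THF) should give the allylic alcohol F3. Hydroxyl-directed Simmons–Smith cyclopropanation (Et2Zn, CH2I2, CH2Cl2) delivers the methylene to the face of the hydroxyl group and gives the cis-fused cyclopropyl carbinol F4. Oxidation (Dess–Martin periodinane) gives the cyclopropyl ketone F5. Li in NH3/THF at −78 °C (short contact time, because of the phenyl groups on silicon) cleaves the exocyclic cyclopropane bond that overlaps with the carbonyl π system. This turns the methylene into the C8 methyl group, whose configuration was fixed by the cyclopropanation, and gives the regiodefined lithium enolate F6, which is trapped in the same flask with MeI, anti to the C8 methyl, to give 11.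

3. Step 8. What may go wrong: slow oxidative addition or transmetalation at the enol triflate next to the quaternary C9, so that hydrolysis or reduction of the triflate takes over. The fallback sets out from ketone 12 and comes back at ester 15. Aldol addition of the lithium enolate of tert-butyl acetate (LiN(i-Pr)2, THF, −78 °C) to 12 gives the β-hydroxy ester F7 (either C10 epimer). Dehydration (SOCl2, pyridine, 0 °C) toward C5 gives 15; the endocyclic alkene is expected because the exocyclic isomer would suffer allylic strain with the quaternary C9.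

**Further compounds**

F1 | step 10 | 2-{(5R,6R)-6-[(3R)-6-bromo-3-({[tert-butyl(diphenyl)silyl]oxy}methyl)hexyl]-5,6-dimethylcyclohex-1-en-1-yl}-N-methoxy-N-methylacetamide | C[C@@H]1CCC=C(CC(=O)N(C)OC)[C@]1(C)CC[C@H](CCCBr)CO[Si](c1ccccc1)(c1ccccc1)C(C)(C)C
F2 | step 10 | 1-{(5R,6R)-6-[(3R)-6-bromo-3-({[tert-butyl(diphenyl)silyl]oxy}methyl)hexyl]-5,6-dimethylcyclohex-1-en-1-yl}-4-methylpent-4-en-2-one | C[C@@H]1CCC=C(CC(=O)CC(C)=C)[C@]1(C)CC[C@H](CCCBr)CO[Si](c1ccccc1)(c1ccccc1)C(C)(C)C
F3 | step 5 | (1S)-2-[(3R)-6-{[tert-butyl(dimethyl)silyl]oxy}-3-({[tert-butyl(diphenyl)silyl]oxy}methyl)hexyl]cyclohex-2-en-1-ol | O[C@H]1CCCC=C1CC[C@H](CCCO[Si](C)(C)C(C)(C)C)CO[Si](c1ccccc1)(c1ccccc1)C(C)(C)C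
F4 | step 5 | (2S)-1-[(3R)-6-{[tert-butyl(dimethyl)silyl]oxy}-3-({[tert-butyl(diphenyl)silyl]oxy}methyl)hexyl]bicyclo[4.1.0]heptan-2-ol, cyclopropane methylene syn to the hydroxyl group | O[C@H]1CCC[C@H]2C[C@@]12CC[C@H](CCCO[Si](C)(C)C(C)(C)C)CO[Si](c1ccccc1)(c1ccccc1)C(C)(C)C
F5 | step 5 | 1-[(3R)-6-{[tert-butyl(dimethyl)silyl]oxy}-3-({[tert-butyl(diphenyl)silyl]oxy}methyl)hexyl]bicyclo[4.1.0]heptan-2-one, ring carbons configured as in F4 | O=C1CCC[C@H]2C[C@@]12CC[C@H](CCCO[Si](C)(C)C(C)(C)C)CO[Si](c1ccccc1)(c1ccccc1)C(C)(C)C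
F6 | step 5 | lithium (3R)-2-[(3R)-6-{[tert-butyl(dimethyl)silyl]oxy}-3-({[tert-butyl(diphenyl)silyl]oxy}methyl)hexyl]-3-methylcyclohex-1-en-1-olate | C[C@@H]1CCCC(O[Li])=C1CC[C@H](CCCO[Si](C)(C)C(C)(C)C)CO[Si](c1ccccc1)(c1ccccc1)C(C)(C)C
F7 | step 8 | tert-butyl 2-{(2R,3R)-2-[(3R)-6-bromo-3-({[tert-butyl(diphenyl)silyl]oxy}methyl)hexyl]-1-hydroxy-2,3-dimethylcyclohexyl}acetate (either epimer at the carbinol carbon) | C[C@@H]1CCCC(O)(CC(=O)OC(C)(C)C)[C@]1(C)CC[C@H](CCCBr)CO[Si](c1ccccc1)(c1ccccc1)C(C)(C)C
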